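The route rests on disconnecting the bond between ring oxygen O-1 and the quaternary carbon C-2 of the 5-oxo-2,5-dihydrofuran ring, together with the neighbouring CH2–aryl bond. C-2 carries CO2Me and an arylmethyl group, so it is the α-carbon of a 3-arylpropanoate, the retron of a Meerwein arylation, while the lactone carboxyl is held cis to it by the C-3=C-4 double bond. In one operation an aryl radical adds to the CH2 terminus of an achiral 2-alkoxy-3-aryl-4-(methoxycarbonyl)penta-2,4-dienoic acid and a chiral copper carboxylate traps the resulting radical, closing the butenolide and setting the (S) centre. Dimethyl 2-oxoglutarate supplies all five backbone carbons; both prenyl groups enter afterwards.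

Key step: step 10

Remark: which antipode of the bisoxazoline ligand leads to the (S) centre cannot be predicted with certainty; the (S,S) ligand is written and its mirror image is the alternative.

Step 1
Reactants: 1 2-bromo-6-methoxyphenol
Product: 2 2-bromo-4-iodo-6-methoxyphenol
Conditions: NIS, TFA (cat.), MeCN, 0 °C to rt
Reagents that add atoms: N-iodosuccinimide, O=C1CCC(=O)N1I
Why: electrophilic aromatic iodination; both ortho positions of the phenol are occupied, so the para position is the only strongly activated site.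

Step 2
Reactants: 2 2-bromo-4-iodo-6-methoxyphenol
Product: 3 3-bromo-5-iodobenzene-1,2-diol
Conditions: BBr3, CH2Cl2, −78 °C to 0 °C; then H2O
Reagents that add atoms: none
Why: Lewis-acid cleavage of the aryl methyl ether, to which both aryl halides are inert, frees the catechol before any acid-sensitive group is present.

Step 3
Reactants: 3 3-bromo-5-iodobenzene-1,2-diol
Product: 4 1-bromo-5-iodo-2,3-bis(methoxymethoxy)benzene
Conditions: MOMCl, i-Pr2NEt, CH2Cl2, 0 °C to rt
Reagents that add atoms: chloromethyl methyl ether, COCCl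
Why: O-alkylation of both phenols (acetal protection) gives ethers that withstand the later base, palladium and radical steps and fall off in mild acid.

Step 4
Reactants: 4 1-bromo-5-iodo-2,3-bis(methoxymethoxy)benzene; 5 dimethyl 2-oxopentanedioate
Product: 6 dimethyl 3-[3-bromo-4,5-bis(methoxymethoxy)phenyl]-2-oxopentanedioate (racemic, in equilibrium with its enol)
Conditions: Pd2(dba)3 (2.5 mol %), P(t-Bu)3·HBF4 (10 mol %), K3PO4, toluene, 70 °C
Reagents that add atoms: none
Why: palladium-catalysed enolate arylation (β-arylation of an α-keto ester) should occur at C-3, the only position α to the ketone, and at the C–I bond, which undergoes oxidative addition well before the hindered C–Br bond.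

Step 5
Reactants: 6 dimethyl 3-[3-bromo-4,5-bis(methoxymethoxy)phenyl]-2-oxopentanedioate
Product: 7 dimethyl 3-[3-bromo-4,5-bis(methoxymethoxy)phenyl]-2-(methoxymethoxy)pent-2-enedioate (E/Z mixture)
Conditions: MOMCl, i-Pr2NEt, CH2Cl2, 0 °C
Reagents that add atoms: chloromethyl methyl ether, COCCl
Why: O-alkylation of the aryl-conjugated enol of the α-keto ester with a hard electrophile should give the enol ether; its double-bond geometry need not be controlled because step 6 corrects it.

Step 6
Reactants: 7 dimethyl 3-[3-bromo-4,5-bis(methoxymethoxy)phenyl]-2-(methoxymethoxy)pent-2-enedioate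
Product: 10 (2E)-3-[3-bromo-4,5-bis(methoxymethoxy)phenyl]-4-(methoxycarbonyl)-2-(methoxymethoxy)penta-2,4-dienoic acid (CO2H cis to C-4), via C-4 hydroxymethyl diester 8 (not isolated), via six-membered lactone 9 (not isolated)
Conditions: (CH2O)n, t-BuOK, THF/t-BuOH, 0 °C to rt; then cold aq. KHSO4
Reagents that add atoms: formaldehyde (from paraformaldehyde), C=O
Why: vinylogous Stobbe condensation, in which the glutaconate anion adds to formaldehyde at C-4, the alkoxide lactonises onto the C-1 ester (possible only with C-1 cis to C-4, the anion equilibrating the geometry) and E1cB ring opening gives the methylene group and the free C-1 acid, so ester differentiation and alkene geometry both follow from the mechanism.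

Step 7
Reactants: 11 2-bromo-4-nitrophenol
Product: 12 2-bromo-4-nitrophenyl acetate
Conditions: Ac2O, pyridine, CH2Cl2, rt
Reagents that add atoms: acetic anhydride, CC(=O)OC(C)=O
Why: O-acylation of the phenol gives a protecting group that is not ionised by the later para-diazonium group and is removed in the final acid methanolysis.

Step 8
Reactants: 12 2-bromo-4-nitrophenyl acetate
Product: 13 4-amino-2-bromophenyl acetate (used at once)
Conditions: H2 (1 atm), sulfided 5% Pt/C, EtOAc, rt
Reagents that add atoms: none
Why: catalytic hydrogenation over sulfided platinum should reduce the nitro group without hydrogenolysis of the C–Br bond or the aryl ester.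

Step 9
Reactants: 13 4-amino-2-bromophenyl acetate
Product: 14 4-acetoxy-3-bromobenzenediazonium tetrafluoroborate
Conditions: NOBF4, MeCN, −30 °C to 0 °C; precipitation with Et2O
Reagents that add atoms: nitrosonium tetrafluoroborate, N#[O+].F[B-](F)(F)F
Why: anhydrous diazotisation with a nitrosonium salt forms only water beside the salt, so the aryl acetate is not exposed to aqueous acid.

Step 10
Reactants: 10 (2E)-3-[3-bromo-4,5-bis(methoxymethoxy)phenyl]-4-(methoxycarbonyl)-2-(methoxymethoxy)penta-2,4-dienoic acid; 14 4-acetoxy-3-bromobenzenediazonium tetrafluoroborate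
Product: 15 methyl (2S)-2-[(4-acetoxy-3-bromophenyl)methyl]-3-[3-bromo-4,5-bis(methoxymethoxy)phenyl]-4-(methoxymethoxy)-5-oxo-2,5-dihydrofuran-2-carboxylate
Conditions: Cu(MeCN)4PF6 (10 mol %), 2,2'-(propane-2,2-diyl)bis[(4S)-4-tert-butyl-4,5-dihydrooxazole] (12 mol %), 2,6-di-tert-butylpyridine, EtOAc, 0 °C to rt, N2, dark
Reagents that add atoms: none
Why: Proposed new method: monovalent copper reduces 14 to the 4-acetoxy-3-bromophenyl radical, which adds to the unsubstituted CH2 terminus of the acrylate unit of 10 (Meerwein arylation), forming the future benzylic CH2–aryl bond and a tertiary radical at C-4 of 10 that is stabilised by the ester and by the adjacent enol-ether double bond; the divalent copper carboxylate of the same molecule, which carries the bisoxazoline, captures this radical, and the trivalent copper alkyl collapses by C–O reductive elimination to the lactone with return of monovalent copper. The closest known reaction type is the copper/bisoxazoline-catalysed enantioselective radical oxyarylation of 4-aryl-4-pentenoic and 2-(1-arylvinyl)benzoic acids with aryldiazonium salts, where a tethered carboxylate traps a tertiary benzylic radical; here an ester replaces the aryl group at the radical centre, which is the part beyond precedent. The five-membered ring closes by bonding of the carboxylate oxygen to the radical-bearing terminus of an allyl system that lies inside the forming ring (geometrically a 5-endo closure, realised as reductive elimination from a six-membered cupracycle), which is possible because the (E) double bond holds CO2H and C-4 cis. The quaternary centre is the only stereocentre and is set under catalyst control by the C2-symmetric ligand on copper during C–O bond formation at the planar, prochiral radical. The step needs aryl radical addition at the acrylate CH2 and not at the tetrasubstituted enol ether (secured by sterics and by the polarity match of an aryl radical with an acrylate), C–O bond formation at C-4 and not at the alkoxy-bearing allyl terminus (which would give a three-membered lactone), and radical capture faster than hydrogen abstraction or oligomerisation (secured by the copper carboxylate being part of the same molecule).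

Step 11
Reactants: 15 methyl (2S)-2-[(4-acetoxy-3-bromophenyl)methyl]-3-[3-bromo-4,5-bis(methoxymethoxy)phenyl]-4-(methoxymethoxy)-5-oxo-2,5-dihydrofuran-2-carboxylate
Product: 16 methyl (2S)-2-{[4-acetoxy-3-(3-methylbut-2-en-1-yl)phenyl]methyl}-3-[3,4-bis(methoxymethoxy)-5-(3-methylbut-2-en-1-yl)phenyl]-4-(methoxymethoxy)-5-oxo-2,5-dihydrofuran-2-carboxylate
Conditions: Pd(PPh3)4 (10 mol %), tributyl(prenyl)stannane (3 equiv), DMF, 90 °C
Reagents that add atoms: tributyl(3-methylbut-2-en-1-yl)stannane, CCCC[Sn](CCCC)(CCCC)CC=C(C)C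
Why: twofold Stille coupling should replace both aryl bromides by linear prenyl groups under neutral conditions that leave the acetate, the acetals and the quaternary centre (no enolisable hydrogen) untouched.

Step 12
Reactants: 16 methyl (2S)-2-{[4-acetoxy-3-(3-methylbut-2-en-1-yl)phenyl]methyl}-3-[3,4-bis(methoxymethoxy)-5-(3-methylbut-2-en-1-yl)phenyl]-4-(methoxymethoxy)-5-oxo-2,5-dihydrofuran-2-carboxylate
Product: 17 methyl (2S)-3-[3,4-dihydroxy-5-(3-methylbut-2-en-1-yl)phenyl]-4-hydroxy-2-{[4-hydroxy-3-(3-methylbut-2-en-1-yl)phenyl]methyl}-5-oxo-2,5-dihydrofuran-2-carboxylate (CNP0460191.1)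
Conditions: HCl (1.25 M) in MeOH, 0 °C to rt
Reagents that add atoms: none
Why: acid-catalysed acetal solvolysis of the three methoxymethyl ethers and transesterification of the aryl acetate should free all four hydroxyl groups, with methanol keeping the methyl ester degenerate and the dilute acid at low temperature sparing the prenyl groups.

Compound list
1 | 2-bromo-6-methoxyphenol | COc1cccc(Br)c1O | starting material
2 | 2-bromo-4-iodo-6-methoxyphenol | COc1cc(I)cc(Br)c1O | intermediate
3 | 3-bromo-5-iodobenzene-1,2-diol | Oc1cc(I)cc(Br)c1O | intermediate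
4 | 1-bromo-5-iodo-2,3-bis(methoxymethoxy)benzene | COCOc1cc(I)cc(Br)c1OCOC | intermediate
5 | dimethyl 2-oxopentanedioate | COC(=O)CCC(=O)C(=O)OC | starting material
6 | dimethyl 3-[3-bromo-4,5-bis(methoxymethoxy)phenyl]-2-oxopentanedioate (racemic) | COC(=O)CC(c1cc(Br)c(OCOC)c(OCOC)c1)C(=O)C(=O)OC | intermediate
7 | dimethyl 3-[3-bromo-4,5-bis(methoxymethoxy)phenyl]-2-(methoxymethoxy)pent-2-enedioate (E/Z mixture) | COC(=O)CC(c1cc(Br)c(OCOC)c(OCOC)c1)=C(OCOC)C(=O)OC | intermediate
8 | dimethyl 3-[3-bromo-4,5-bis(methoxymethoxy)phenyl]-4-(hydroxymethyl)-2-(methoxymethoxy)pent-2-enedioate | COC(=O)C(CO)C(c1cc(Br)c(OCOC)c(OCOC)c1)=C(OCOC)C(=O)OC | intermediate (not isolated)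
9 | methyl 4-[3-bromo-4,5-bis(methoxymethoxy)phenyl]-5-(methoxymethoxy)-6-oxo-3,6-dihydro-2H-pyran-3-carboxylate | COC(=O)C1COC(=O)C(OCOC)=C1c1cc(Br)c(OCOC)c(OCOC)c1 | intermediate (not isolated)
10 | (2E)-3-[3-bromo-4,5-bis(methoxymethoxy)phenyl]-4-(methoxycarbonyl)-2-(methoxymethoxy)penta-2,4-dienoic acid | OC(=O)/C(OCOC)=C(\C(=C)C(=O)OC)c1cc(Br)c(OCOC)c(OCOC)c1 | intermediate
11 | 2-bromo-4-nitrophenol | Oc1ccc([N+](=O)[O-])cc1Br | starting material
12 | 2-bromo-4-nitrophenyl acetate | CC(=O)Oc1ccc([N+](=O)[O-])cc1Br | intermediate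
13 | 4-amino-2-bromophenyl acetate | CC(=O)Oc1ccc(N)cc1Br | intermediate
14 | 4-acetoxy-3-bromobenzenediazonium tetrafluoroborate | CC(=O)Oc1ccc([N+]#N)cc1Br.F[B-](F)(F)F | intermediate
15 | methyl (2S)-2-[(4-acetoxy-3-bromophenyl)methyl]-3-[3-bromo-4,5-bis(methoxymethoxy)phenyl]-4-(methoxymethoxy)-5-oxo-2,5-dihydrofuran-2-carboxylate | COC(=O)[C@@]1(Cc2ccc(OC(C)=O)c(Br)c2)OC(=O)C(OCOC)=C1c1cc(OCOC)c(OCOC)c(Br)c1 | intermediate
16 | methyl (2S)-2-{[4-acetoxy-3-(3-methylbut-2-en-1-yl)phenyl]methyl}-3-[3,4-bis(methoxymethoxy)-5-(3-methylbut-2-en-1-yl)phenyl]-4-(methoxymethoxy)-5-oxo-2,5-dihydrofuran-2-carboxylate | COC(=O)[C@@]1(Cc2ccc(OC(C)=O)c(CC=C(C)C)c2)OC(=O)C(OCOC)=C1c1cc(OCOC)c(OCOC)c(CC=C(C)C)c1 | intermediate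
17 | methyl (2S)-3-[3,4-dihydroxy-5-(3-methylbut-2-en-1-yl)phenyl]-4-hydroxy-2-{[4-hydroxy-3-(3-methylbut-2-en-1-yl)phenyl]methyl}-5-oxo-2,5-dihydrofuran-2-carboxylate | COC(=O)[C@@]1(Cc2ccc(O)c(CC=C(C)C)c2)OC(=O)C(O)=C1c1cc(O)c(O)c(CC=C(C)C)c1 | target

Total step count: 12. Longest linear sequence: 9 steps (steps 1 to 6, then 10 to 12).

Steps most likely to fail

Step 10 (proposed new method). The copper-bound carboxylate may discriminate poorly between the two faces of a radical that is α to an ester and not benzylic, and the radical may be lost to hydrogen abstraction or acrylate oligomerisation before capture. The fallback sets out from 10 and uses a classical Meerwein bromoarylation with 14 (CuBr cat., LiBr, MeCN, 0 °C), which should give racemic (2E)-5-(4-acetoxy-3-bromophenyl)-4-bromo-3-[3-bromo-4,5-bis(methoxymethoxy)phenyl]-4-(methoxycarbonyl)-2-(methoxymethoxy)pent-2-enoic acid F1. Displacement of the tertiary allylic bromide by the cis carboxylate (NaHCO3, DMF, rt) should then give the racemic lactone, methyl 2-[(4-acetoxy-3-bromophenyl)methyl]-3-[3-bromo-4,5-bis(methoxymethoxy)phenyl]-4-(methoxymethoxy)-5-oxo-2,5-dihydrofuran-2-carboxylate F2. Preparative chromatography on a chiral stationary phase separates it into 15, where the route is rejoined, and the discarded (2R) enantiomer F3.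

Step 6. The aldol adduct may lose water directly without passing through the lactone, which removes the ester differentiation, and the dienolate may add to the acrylate product. The fallback sets out from 7. Saponification of both esters (LiOH, THF/H2O) gives 3-[3-bromo-4,5-bis(methoxymethoxy)phenyl]-2-(methoxymethoxy)pent-2-enedioic acid F4, and dehydration (Ac2O, rt) closes the cyclic anhydride 4-[3-bromo-4,5-bis(methoxymethoxy)phenyl]-5-(methoxymethoxy)-2H-pyran-2,6(3H)-dione F5, which fixes the cis geometry. Methanolysis at the non-conjugated carbonyl (MeOH, rt) should give the half-ester (2Z)-3-[3-bromo-4,5-bis(methoxymethoxy)phenyl]-5-methoxy-2-(methoxymethoxy)-5-oxopent-2-enoic acid F6. A Mannich reaction of its dianion (LiN(SiMe3)2, then dimethylmethyleneammonium iodide) gives the amine (2Z)-3-[3-bromo-4,5-bis(methoxymethoxy)phenyl]-4-[(dimethylamino)methyl]-5-methoxy-2-(methoxymethoxy)-5-oxopent-2-enoic acid F7, and N-methylation with elimination (MeI, then NaHCO3) rejoins the route at 10.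

Step 4. The keto ester enolate may condense with itself at the reaction temperature, and the active catalyst may go on to insert into the C–Br bond once the iodide is consumed. The fallback sets out from 4. Iodine–magnesium exchange (i-PrMgCl·LiCl, THF, −40 °C) and formylation with DMF give 3-bromo-4,5-bis(methoxymethoxy)benzaldehyde F8. Horner–Wadsworth–Emmons olefination with methyl 2-(tert-butyldimethylsilyloxy)-2-(dimethoxyphosphoryl)acetate (LiN(SiMe3)2, THF, −78 °C) gives methyl 3-[3-bromo-4,5-bis(methoxymethoxy)phenyl]-2-(tert-butyldimethylsilyloxy)prop-2-enoate F9, and desilylation (Bu4NF, AcOH, THF) gives methyl 3-[3-bromo-4,5-bis(methoxymethoxy)phenyl]-2-oxopropanoate F10. C-alkylation of its enolate with methyl bromoacetate (K2CO3, acetone) rejoins the route at 6.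

Further compounds
F1 | step 10 | (2E)-5-(4-acetoxy-3-bromophenyl)-4-bromo-3-[3-bromo-4,5-bis(methoxymethoxy)phenyl]-4-(methoxycarbonyl)-2-(methoxymethoxy)pent-2-enoic acid (racemic) | OC(=O)/C(OCOC)=C(\C(Br)(Cc1ccc(OC(C)=O)c(Br)c1)C(=O)OC)c1cc(Br)c(OCOC)c(OCOC)c1
F2 | step 10 | methyl 2-[(4-acetoxy-3-bromophenyl)methyl]-3-[3-bromo-4,5-bis(methoxymethoxy)phenyl]-4-(methoxymethoxy)-5-oxo-2,5-dihydrofuran-2-carboxylate (racemic) | COC(=O)C1(Cc2ccc(OC(C)=O)c(Br)c2)OC(=O)C(OCOC)=C1c1cc(OCOC)c(OCOC)c(Br)c1
F3 | step 10 | methyl (2R)-2-[(4-acetoxy-3-bromophenyl)methyl]-3-[3-bromo-4,5-bis(methoxymethoxy)phenyl]-4-(methoxymethoxy)-5-oxo-2,5-dihydrofuran-2-carboxylate | COC(=O)[C@]1(Cc2ccc(OC(C)=O)c(Br)c2)OC(=O)C(OCOC)=C1c1cc(OCOC)c(OCOC)c(Br)c1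
F4 | step 6 | 3-[3-bromo-4,5-bis(methoxymethoxy)phenyl]-2-(methoxymethoxy)pent-2-enedioic acid | OC(=O)CC(c1cc(Br)c(OCOC)c(OCOC)c1)=C(OCOC)C(=O)O
F5 | step 6 | 4-[3-bromo-4,5-bis(methoxymethoxy)phenyl]-5-(methoxymethoxy)-2H-pyran-2,6(3H)-dione | COCOC1=C(c2cc(Br)c(OCOC)c(OCOC)c2)CC(=O)OC1=O
F6 | step 6 | (2Z)-3-[3-bromo-4,5-bis(methoxymethoxy)phenyl]-5-methoxy-2-(methoxymethoxy)-5-oxopent-2-enoic acid | OC(=O)/C(OCOC)=C(\CC(=O)OC)c1cc(Br)c(OCOC)c(OCOC)c1
F7 | step 6 | (2Z)-3-[3-bromo-4,5-bis(methoxymethoxy)phenyl]-4-[(dimethylamino)methyl]-5-methoxy-2-(methoxymethoxy)-5-oxopent-2-enoic acid | OC(=O)/C(OCOC)=C(\C(CN(C)C)C(=O)OC)c1cc(Br)c(OCOC)c(OCOC)c1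
F8 | step 4 | 3-bromo-4,5-bis(methoxymethoxy)benzaldehyde | COCOc1cc(C=O)cc(Br)c1OCOC
F9 | step 4 | methyl 3-[3-bromo-4,5-bis(methoxymethoxy)phenyl]-2-(tert-butyldimethylsilyloxy)prop-2-enoate | COC(=O)C(O[Si](C)(C)C(C)(C)C)=Cc1cc(Br)c(OCOC)c(OCOC)c1
F10 | step 4 | methyl 3-[3-bromo-4,5-bis(methoxymethoxy)phenyl]-2-oxopropanoate | COC(=O)C(=O)Cc1cc(Br)c(OCOC)c(OCOC)c1
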